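**Retrosynthetic overview** (C1' = carbinol carbon, C2' = CMe2, C4' = ring CH2 next to C1')
- The naphthazarin is unmasked last from a 1,4,5,8-tetramethoxynaphthalene; the angelate comes from the tertiary alkoxide and angelic anhydride.
- The cyclobutane is closed at C1'–C4': an α-carbamoyloxy benzyllithium (an aroyl-anion equivalent at the alcohol oxidation level) displaces a primary chloride stereospecifically.
- The open-chain carbamate comes from an (S)-homoallylic alcohol made by enantioselective tert-prenylation of the naphthaldehyde (C1'–C2' bond, source of the stereocentre); the chloride comes from the vinyl group.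
- Ring order: the naphthalene bicycle is bought, the cyclobutane is formed in step 5, the quinone ring is revealed in step 8.

Assumption: the ring closure in step 5 is taken to invert the lithiated carbon, so the SEGPHOS enantiomer in step 2 is the one that gives the (S)-carbinol; if the first configurational check on the cyclobutanol shows the opposite overall sense, the ligand enantiomer is switched in step 2 and nothing else changes.

**Step 1**
Reactants: 1 1,4,5,8-tetramethoxynaphthalene
Product: 3 1,4,5,8-tetramethoxynaphthalene-2-carbaldehyde, via iminium chloride 2 (not isolated)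
Conditions: POCl3, DMF, 0 to 70 °C; then aq NaOAc
Reagents that add atoms: N,N-dimethylformamide CN(C)C=O; water O
Why: Vilsmeier–Haack formylation of the very electron-rich arene, whose four free positions are equivalent, so only one mono-aldehyde can form.

**Step 2**
Reactants: 3 1,4,5,8-tetramethoxynaphthalene-2-carbaldehyde; 4 3-methylbuta-1,2-diene
Product: 5 (S)-2,2-dimethyl-1-(1,4,5,8-tetramethoxynaphthalen-2-yl)but-3-en-1-ol
Conditions: [Ir(cod)Cl]2 (2.5 mol%), SEGPHOS (5 mol%, its enantiomer chosen for the (S)-carbinol), 4-cyano-3-nitrobenzoic acid (10 mol%), Cs2CO3 (20 mol%), i-PrOH (2 equiv), THF, 50 °C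
Reagents that add atoms: none
Why: Krische transfer-hydrogenative carbonyl tert-prenylation, in which the allene is hydrometallated to a 1,1-dimethylallyl-iridium species that adds to the aldehyde through a closed chair transition state, the chiral bisphosphine choosing the aldehyde face and so setting the (S)-carbinol while isopropanol serves as reductant.

**Step 3**
Reactants: 5 (S)-2,2-dimethyl-1-(1,4,5,8-tetramethoxynaphthalen-2-yl)but-3-en-1-ol
Product: 7 (S)-2,2-dimethyl-1-(1,4,5,8-tetramethoxynaphthalen-2-yl)but-3-en-1-yl N,N-diisopropylcarbamate, via sodium alkoxide 6 (not isolated)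
Conditions: NaH, THF, 0 °C; then ClC(O)N(i-Pr)2, reflux
Reagents that add atoms: N,N-diisopropylcarbamoyl chloride CC(C)N(C(C)C)C(Cl)=O
Why: O-carbamoylation of the alkoxide installs the lithiation-directing Hoppe carbamate before any leaving group is present (so no tetrahydrofuran can form) and does not touch the stereocentre.

**Step 4**
Reactants: 7 (S)-2,2-dimethyl-1-(1,4,5,8-tetramethoxynaphthalen-2-yl)but-3-en-1-yl N,N-diisopropylcarbamate
Product: 9 (S)-4-chloro-2,2-dimethyl-1-(1,4,5,8-tetramethoxynaphthalen-2-yl)butyl N,N-diisopropylcarbamate, via alkylzirconocene chloride 8 (not isolated)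
Conditions: Cp2Zr(H)Cl, THF, 23 °C; then N-chlorosuccinimide, 0 °C
Reagents that add atoms: N-chlorosuccinimide O=C1CCC(=O)N1Cl
Why: Schwartz hydrozirconation puts zirconium on the terminal carbon of the neopentyl-type vinyl group (anti-Markovnikov, steric control) and the C–Zr bond is then cleaved by chlorine transfer faster than the arene can be chlorinated, the hindered carbamate and the stereocentre staying untouched.

**Step 5**
Reactants: 9 (S)-4-chloro-2,2-dimethyl-1-(1,4,5,8-tetramethoxynaphthalen-2-yl)butyl N,N-diisopropylcarbamate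
Product: 11 (R)-2,2-dimethyl-1-(1,4,5,8-tetramethoxynaphthalen-2-yl)cyclobutyl N,N-diisopropylcarbamate, via benzylic organolithium 10 (not isolated)
Conditions: s-BuLi, TMEDA, Et2O, −78 °C; then −78 to −40 °C
Reagents that add atoms: none
Why: Proposed new method: the carbamate carbonyl pre-coordinates s-BuLi and delivers it to the benzylic C–H with retention, giving an α-carbamoyloxy benzyllithium (a d1 aroyl-anion equivalent, configurationally stable at −78 °C) whose carbon, formerly the aldehyde carbon, attacks the primary chloride in a 4-exo-tet SN2 closure anti to lithium, as lithiated benzylic carbamates do with alkyl halides, so the (S)-centre becomes the (R)-quaternary centre; the closest known reactions are Hoppe lithiation–substitution and cycloalkylation of carbamates and Beak-type lithiation–cyclisation of N-Boc-N-(chloroalkyl)benzylamines.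

**Step 6**
Reactants: 11 (R)-2,2-dimethyl-1-(1,4,5,8-tetramethoxynaphthalen-2-yl)cyclobutyl N,N-diisopropylcarbamate
Product: 12 (R)-2,2-dimethyl-1-(1,4,5,8-tetramethoxynaphthalen-2-yl)cyclobutan-1-ol
Conditions: LiAlH4, THF, reflux; then Na2SO4·10H2O
Reagents that add atoms: none
Why: Reductive cleavage of the Hoppe carbamate by hydride attack at the carbamate carbonyl frees the tertiary alkoxide without breaking the C1'–O bond, so the (R)-configuration is retained, and the neutral quench spares the acid-labile benzylic cyclobutanol.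

**Step 7**
Reactants: 12 (R)-2,2-dimethyl-1-(1,4,5,8-tetramethoxynaphthalen-2-yl)cyclobutan-1-ol; 13 angelic anhydride, (Z)-2-methylbut-2-enoic anhydride
Product: 15 (R)-2,2-dimethyl-1-(1,4,5,8-tetramethoxynaphthalen-2-yl)cyclobutyl (Z)-2-methylbut-2-enoate, via potassium alkoxide 14 (not isolated)
Conditions: KN(SiMe3)2, THF, −78 °C; then 13, −78 to 0 °C; aq NH4Cl
Reagents that add atoms: none
Why: Acylation of the pre-formed hindered alkoxide with the symmetrical anhydride at low temperature is fast and irreversible, which avoids the Z-to-E (angelate-to-tiglate) isomerisation seen with angeloyl chloride or amine-promoted couplings, and the stereocentre is not involved.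

**Step 8**
Reactants: 15 (R)-2,2-dimethyl-1-(1,4,5,8-tetramethoxynaphthalen-2-yl)cyclobutyl (Z)-2-methylbut-2-enoate
Product: 16 (R)-1-(1,4-dimethoxy-5,8-dioxo-5,8-dihydronaphthalen-2-yl)-2,2-dimethylcyclobutyl (Z)-2-methylbut-2-enoate
Conditions: (NH4)2Ce(NO3)6, MeCN–H2O (4:1), 0 °C, 10 min
Reagents that add atoms: water O
Why: Oxidative demethylation of a 1,4-dimethoxyarene (two single-electron oxidations, water adding at the ipso carbons, methanol leaving) is expected to take place in the unsubstituted ring because the ring carrying the bulky, inductively withdrawing acyloxycyclobutyl group is shielded and deactivated, and the short cold reaction spares the tertiary ester.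

**Step 9**
Reactants: 16 (R)-1-(1,4-dimethoxy-5,8-dioxo-5,8-dihydronaphthalen-2-yl)-2,2-dimethylcyclobutyl (Z)-2-methylbut-2-enoate
Product: 17 (R)-1-(5,8-dihydroxy-1,4-dioxo-1,4-dihydronaphthalen-2-yl)-2,2-dimethylcyclobutyl (Z)-2-methylbut-2-enoate
Conditions: BCl3, CH2Cl2, −78 to −20 °C; then H2O
Reagents that add atoms: none
Why: Chelation-assisted peri-demethylation, in which BCl3 bridges each quinone carbonyl and its peri-methoxy oxygen and chloride removes the methyl group by SN2, leaves the tertiary ester (para to a carbonyl-bearing ring carbon, hence poorly ionisable) intact, and because naphthazarins tautomerise freely the 6-substituted and 2-substituted forms are one compound, the target.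

**Compound list**
1 | 1,4,5,8-tetramethoxynaphthalene | COc1ccc(OC)c2c(OC)ccc(OC)c12 | starting material
2 | N,N-dimethyl(1,4,5,8-tetramethoxynaphthalen-2-yl)methaniminium chloride | C[N+](C)=Cc1cc(OC)c2c(OC)ccc(OC)c2c1OC.[Cl-] | intermediate
3 | 1,4,5,8-tetramethoxynaphthalene-2-carbaldehyde | O=Cc1cc(OC)c2c(OC)ccc(OC)c2c1OC | intermediate
4 | 3-methylbuta-1,2-diene | CC(C)=C=C | starting material
5 | (S)-2,2-dimethyl-1-(1,4,5,8-tetramethoxynaphthalen-2-yl)but-3-en-1-ol | O[C@H](c1cc(OC)c2c(OC)ccc(OC)c2c1OC)C(C)(C)C=C | intermediate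
6 | sodium (S)-2,2-dimethyl-1-(1,4,5,8-tetramethoxynaphthalen-2-yl)but-3-en-1-olate | [Na+].[O-][C@H](c1cc(OC)c2c(OC)ccc(OC)c2c1OC)C(C)(C)C=C | intermediate
7 | (S)-2,2-dimethyl-1-(1,4,5,8-tetramethoxynaphthalen-2-yl)but-3-en-1-yl N,N-diisopropylcarbamate | CC(C)N(C(C)C)C(=O)O[C@H](c1cc(OC)c2c(OC)ccc(OC)c2c1OC)C(C)(C)C=C | intermediate
8 | chlorobis(cyclopentadienyl)[(S)-4-(N,N-diisopropylcarbamoyloxy)-3,3-dimethyl-4-(1,4,5,8-tetramethoxynaphthalen-2-yl)butyl]zirconium (cyclopentadienyl rings drawn σ-bound) | CC(C)N(C(C)C)C(=O)O[C@H](c1cc(OC)c2c(OC)ccc(OC)c2c1OC)C(C)(C)CC[Zr](Cl)(C1C=CC=C1)C1C=CC=C1 | intermediate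
9 | (S)-4-chloro-2,2-dimethyl-1-(1,4,5,8-tetramethoxynaphthalen-2-yl)butyl N,N-diisopropylcarbamate | CC(C)N(C(C)C)C(=O)O[C@H](c1cc(OC)c2c(OC)ccc(OC)c2c1OC)C(C)(C)CCCl | intermediate
10 | [4-chloro-1-(N,N-diisopropylcarbamoyloxy)-2,2-dimethyl-1-(1,4,5,8-tetramethoxynaphthalen-2-yl)butyl]lithium, lithium in the place of the benzylic hydrogen of 9 | CC(C)N(C(C)C)C(=O)O[C@]([Li])(c1cc(OC)c2c(OC)ccc(OC)c2c1OC)C(C)(C)CCCl | intermediate
11 | (R)-2,2-dimethyl-1-(1,4,5,8-tetramethoxynaphthalen-2-yl)cyclobutyl N,N-diisopropylcarbamate | CC(C)N(C(C)C)C(=O)O[C@]1(c2cc(OC)c3c(OC)ccc(OC)c3c2OC)CCC1(C)C | intermediate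
12 | (R)-2,2-dimethyl-1-(1,4,5,8-tetramethoxynaphthalen-2-yl)cyclobutan-1-ol | O[C@]1(c2cc(OC)c3c(OC)ccc(OC)c3c2OC)CCC1(C)C | intermediate
13 | angelic anhydride, (Z)-2-methylbut-2-enoic anhydride | C/C=C(/C)C(=O)OC(=O)/C(C)=C\C | starting material
14 | potassium (R)-2,2-dimethyl-1-(1,4,5,8-tetramethoxynaphthalen-2-yl)cyclobutan-1-olate | [K+].[O-][C@]1(c2cc(OC)c3c(OC)ccc(OC)c3c2OC)CCC1(C)C | intermediate
15 | (R)-2,2-dimethyl-1-(1,4,5,8-tetramethoxynaphthalen-2-yl)cyclobutyl (Z)-2-methylbut-2-enoate | C/C=C(/C)C(=O)O[C@]1(c2cc(OC)c3c(OC)ccc(OC)c3c2OC)CCC1(C)C | intermediate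
16 | (R)-1-(1,4-dimethoxy-5,8-dioxo-5,8-dihydronaphthalen-2-yl)-2,2-dimethylcyclobutyl (Z)-2-methylbut-2-enoate | C/C=C(/C)C(=O)O[C@]1(c2cc(OC)c3C(=O)C=CC(=O)c3c2OC)CCC1(C)C | intermediate
17 | (R)-1-(5,8-dihydroxy-1,4-dioxo-1,4-dihydronaphthalen-2-yl)-2,2-dimethylcyclobutyl (Z)-2-methylbut-2-enoate | C/C=C(/C)C(=O)O[C@]1(C2=CC(=O)c3c(O)ccc(O)c3C2=O)CCC1(C)C | target

**Totals**
Total step count: 9. Longest linear sequence: 9 steps (1 to 17).

**Steps most likely to fail**

Step 5. The benzylic C–H sits between a quaternary carbon and an ortho-methoxy group, so lithiation may be slow and ring lithiation may compete; a slow four-membered closure would also let the organolithium racemise or undergo 1,2-carbamoyl shift. The fallback sets out from compound 1 and comes back at compound 12. Compound 1 is brominated (N-bromosuccinimide, MeCN, 0 °C) to 2-bromo-1,4,5,8-tetramethoxynaphthalene F1. Bromine–lithium exchange (n-BuLi, THF, −78 °C) and addition of the aryllithium to bought 2,2-dimethylcyclobutanone F2 give racemic 2,2-dimethyl-1-(1,4,5,8-tetramethoxynaphthalen-2-yl)cyclobutan-1-ol F3. Preparative chiral SFC of F3 delivers 12, and steps 7 to 9 follow unchanged.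

Step 7. The tertiary, doubly flanked alkoxide may acylate slowly, and any base-mediated equilibration would give the tiglate. The fallback sets out from compound 12 and comes back at compound 15. Alkoxide 14 is acylated with the smaller, more reactive 2-[bis(2,2,2-trifluoroethoxy)phosphoryl]propanoyl chloride F4 to give (R)-2,2-dimethyl-1-(1,4,5,8-tetramethoxynaphthalen-2-yl)cyclobutyl 2-[bis(2,2,2-trifluoroethoxy)phosphoryl]propanoate F5. A Still–Gennari olefination of F5 with acetaldehyde (KN(SiMe3)2, 18-crown-6, THF, −78 °C) then builds the (Z)-2-methylbut-2-enoate on the hindered oxygen and gives 15.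

Step 9. The Lewis acid may ionise the tertiary benzylic ester or add to the enoate before both methyl groups are gone. The fallback sets out from compound 16 and comes back at compound 17. Compound 16 is oxidised further (AgO, 6 M HNO3, acetone, 23 °C, 5 min) to (R)-2,2-dimethyl-1-(1,4,5,8-tetraoxo-1,4,5,8-tetrahydronaphthalen-2-yl)cyclobutyl (Z)-2-methylbut-2-enoate F6. Mild reduction of F6 (aq Na2S2O4, EtOAc, 0 °C) gives the naphthazarin 17 without any Lewis acid.

**Further compounds**
F1 | step 5 | 2-bromo-1,4,5,8-tetramethoxynaphthalene | Brc1cc(OC)c2c(OC)ccc(OC)c2c1OC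
F2 | step 5 | 2,2-dimethylcyclobutanone | CC1(C)CCC1=O
F3 | step 5 | racemic 2,2-dimethyl-1-(1,4,5,8-tetramethoxynaphthalen-2-yl)cyclobutan-1-ol | OC1(c2cc(OC)c3c(OC)ccc(OC)c3c2OC)CCC1(C)C
F4 | step 7 | 2-[bis(2,2,2-trifluoroethoxy)phosphoryl]propanoyl chloride | CC(C(Cl)=O)P(=O)(OCC(F)(F)F)OCC(F)(F)F
F5 | step 7 | (R)-2,2-dimethyl-1-(1,4,5,8-tetramethoxynaphthalen-2-yl)cyclobutyl 2-[bis(2,2,2-trifluoroethoxy)phosphoryl]propanoate | CC(C(=O)O[C@]1(c2cc(OC)c3c(OC)ccc(OC)c3c2OC)CCC1(C)C)P(=O)(OCC(F)(F)F)OCC(F)(F)F
F6 | step 9 | (R)-2,2-dimethyl-1-(1,4,5,8-tetraoxo-1,4,5,8-tetrahydronaphthalen-2-yl)cyclobutyl (Z)-2-methylbut-2-enoate | C/C=C(/C)C(=O)O[C@]1(C2=CC(=O)C3=C(C2=O)C(=O)C=CC3=O)CCC1(C)C
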